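## Structural features

The target is an achiral bicoumarin ether: unit A is a 7-methoxycoumarin (benzene ring A fused to pyranone ring C), unit B is a 5,7-dihydroxycoumarin (benzene ring B fused to pyranone ring D), and one oxygen joins C8 of ring A to C8 of ring B. There is no stereocentre, so all the difficulty is constitutional. Each ether carbon sits between two oxygen-bearing carbons (C7 and C8a of its ring), so the diaryl ether is tetra-ortho-substituted and electron-rich on both sides. This is the worst case for copper- or palladium-mediated etherification, and it also rules out an aryne, because a phenoxide adds to an alkoxy-aryne at the carbon remote from the alkoxy group and cannot place an aryloxy group between two oxygens. Ring B is a phloroglucinol nucleus in which C6 and C8 are nearly equivalent, so any route through a 5,7-dihydroxycoumarin or a free 2-aryloxyphloroglucinol must choose between the 6- and the 8-aryloxy isomer. The fragile groups are the two lactones (opened by hot base), the phloroglucinol-type phenols (oxidation, C-alkylation) and the ring-A methyl ether, which must outlast whatever protects ring B. The key step exploits the fact that C8 of ring B is C2 of a resorcinol whose para oxygen (the future O5) can be capped: a diazo group on that carbon makes it an electrophilic quinoid carbene carbon, and the resulting 2-aryloxy-5-alkoxyresorcinol has a mirror plane through C8 and C5 of ring B, so the two sites at which ring D can close are identical. In one sentence: the hindered ether bond is made by O–H insertion of a rhodium quinoid carbene, generated at the future C8 of ring B from a 2-diazoresorcinol-type quinone diazide, into the C8 hydroxyl of the preformed ring-A coumarin.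

## Logic of the disconnections

16 is traced back to 15 by cutting the O5–CH2Ph bond of ring B. The benzyl group is the device that makes O5 different from the two oxygens beside the ether carbon. The gain in simplicity is small. The forward step must cleave one benzyl ether and spare the aryl methyl ether, the diaryl ether and both lactones.

15 is traced back to 12 and 13 (through 14) by cutting C4–C4a and O1–C2 of ring D. The cut is made here because 12 is symmetric: its two free ring carbons are equivalent, each lies ortho to a free hydroxyl, and O5 is blocked, so only one coumarin can form. A whole ring is removed and the 6/8 regiochemistry problem disappears. The forward step needs C–C bond formation at the arene (not O-vinylation), a single annulation, and conditions that keep the benzyl ether.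

12 is traced back to 5 and 11 by cutting the bond between the ether oxygen and the ring-B carbon. This is the key disconnection: ring B, normally a nucleophile, is used as a carbene at exactly that carbon, so the oxygen of 5 can attack it. The gain is the largest of the route: two fragments of similar size, one of them symmetric, and no metal-mediated coupling of two crowded, electron-rich aryl partners. The forward step demands that O–H insertion into 5 outruns ring contraction, self-reaction of 11 and attack on carbon.

11 is traced back through 9 and 8 to 6, 7 and 10 by functional group changes only (diazo from amine, amine from nitro, benzyl ether from phenol). The nitro group of 6 marks the future ether carbon without ambiguity and makes the para hydroxyl the most acidic, so it alone is benzylated. The forward steps need mono-alkylation at that oxygen, a nitro reduction that leaves the benzyl ether, and a diazotization free of azo coupling.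

5 is traced back to 1 and 2 (through 3 and 4) by cutting C3=C4 and O1–C2 of ring C. 1 already carries all three oxygens of ring A in the right places, so only the two-carbon unit has to be added. The forward step needs olefination followed by lactonization onto the only hydroxyl ortho to the side chain.

## Other disconnections considered

Alternative 1: the first idea is to cut the same ether bond for a copper-mediated Ullmann coupling of 5 with 5,7-bis(benzyloxy)-8-bromocoumarin A1, giving the bis-benzyl ether A2 of the target, then double debenzylation. The chosen plan is preferred on three grounds. A1 requires halogenation of a 5,7-dialkoxycoumarin at C8 in competition with C6 and C3. The coupling must bring two di-ortho-substituted, electron-rich partners together on one copper centre, where both aryl halide activation and C–O reductive elimination are slowed. The hot basic medium opens both lactones. The carbene route forms the bond at a planar carbon and takes its regiochemistry from a nitro group.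

Alternative 2: ring A could be carried as a saturated ring and aromatized late. Rhodium-catalysed O–H insertion of 2-diazocyclohexane-1,3-dione A3 into 5,7-bis(benzyloxy)-8-hydroxycoumarin A4 would give the 2-aryloxy-1,3-dione A5. Methyl enol ether formation and dehydrogenation would give the 2-aryloxy-3-methoxyphenol A6, and annulation of ring C would give A2, then debenzylation. The polarity reversal is the same, and desymmetrizing the dione by O-methylation is attractive. However, A4 needs an oxygen placed at C8 of a 5,7-dioxygenated coumarin, which brings back the C6/C8 ambiguity. Four operations would follow the union instead of two, and the dehydrogenation would have to be run beside an oxidizable benzyloxy arene. Placing the carbene on ring B solves the ether bond and the ring-B regiochemistry together.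

Alternative 3: ring B could be built around an sp3 carbon. O-alkylation of 5 with a bromomalonate ester would give the aryloxymalonate A7. A [3+3] double Claisen condensation with an acetonedicarboxylate ester would give the phloroglucinol diester A8, and hydrolysis with decarboxylation would give the 2-aryloxyphloroglucinol A9 for annulation. The ether bond would be easy to make, but A9 has three free hydroxyls, so ring D can close on either oxygen next to the new side chain and the 6-aryloxy isomer A10 would accompany the target. The strong base needed for the double Claisen condensation would also open the lactone of unit A, and the sequence is longer.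

Key step: step 5

Assumption: the SMILES carries no stereodescriptor and rotation about the ether bonds is taken as free, so the target is treated as one achiral compound; 1, 2, 6, 7, 10 and 13 are taken as purchasable.

## Route

Step 1
Reactants: 1 2,3-dihydroxy-4-methoxybenzaldehyde; 2 ethyl (triphenylphosphoranylidene)acetate
Product: 5 8-hydroxy-7-methoxy-2H-chromen-2-one, via ethyl (E)-3-(2,3-dihydroxy-4-methoxyphenyl)prop-2-enoate 3 (not isolated), via ethyl (Z)-3-(2,3-dihydroxy-4-methoxyphenyl)prop-2-enoate 4 (not isolated)
Conditions: Ph3P=CHCO2Et (1.2 equiv), PhNEt2, reflux (ca. 215 °C), Ar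
Reagents that add atoms: ethyl (triphenylphosphoranylidene)acetate (2), CCOC(=O)C=P(c1ccccc1)(c1ccccc1)c1ccccc1
Why: Wittig olefination of the salicylaldehyde with the stabilized ylide should give the cinnamate 3, which at this temperature equilibrates with 4, and 4 lactonizes onto the only hydroxyl ortho to the side chain with loss of ethanol; the second catechol hydroxyl cannot reach the ester and stays free as the C8 hydroxyl.

Step 2
Reactants: 6 2-nitrobenzene-1,3,5-triol; 7 benzyl bromide
Product: 8 5-(benzyloxy)-2-nitrobenzene-1,3-diol
Conditions: BnBr (1.0 equiv), KHCO3 (1.05 equiv), DMF, 0 °C to rt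
Reagents that add atoms: benzyl bromide (7), BrCc1ccccc1
Why: Williamson ether synthesis under acidity control: the hydroxyl para to the nitro group is the most acidic and the only one not held in a hydrogen bond to a nitro oxygen, so one equivalent of a weak base should form and alkylate that phenoxide selectively, as with other ortho,para-dihydroxy nitroarenes and acylphloroglucinols.

Step 3
Reactants: 8 5-(benzyloxy)-2-nitrobenzene-1,3-diol
Product: 9 2-amino-5-(benzyloxy)benzene-1,3-diol
Conditions: H2 (1 atm), sulfided Pt/C (5 wt% Pt, 2 mol%), EtOAc, rt; filtration under Ar, used at once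
Reagents that add atoms: none
Why: Catalytic hydrogenation of the nitro group; sulfided platinum reduces nitro groups but is a poor hydrogenolysis catalyst, so the benzyl ether should survive, and the air-sensitive aminoresorcinol is kept under argon and carried on directly.

Step 4
Reactants: 9 2-amino-5-(benzyloxy)benzene-1,3-diol; 10 tert-butyl nitrite
Product: 11 3-(benzyloxy)-6-diazo-5-hydroxycyclohexa-2,4-dien-1-one
Conditions: t-BuONO (1.05 equiv), AcOH (0.1 equiv), THF, −15 °C to 0 °C, dark; precipitation with hexane
Reagents that add atoms: tert-butyl nitrite (10), CC(C)(C)ON=O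
Why: Diazotization of an ortho-aminophenol with an alkyl nitrite: the diazonium ion loses a phenolic proton to give the neutral quinone diazide, which is stabilized by the para benzyloxy oxygen; one equivalent of nitrite at low temperature is chosen to limit C-nitrosation and azo coupling.

Step 5
Reactants: 5 8-hydroxy-7-methoxy-2H-chromen-2-one; 11 3-(benzyloxy)-6-diazo-5-hydroxycyclohexa-2,4-dien-1-one
Product: 12 8-[4-(benzyloxy)-2,6-dihydroxyphenoxy]-7-methoxy-2H-chromen-2-one
Conditions: Rh2(OAc)4 (2 mol%), 5 (1.5 equiv), 4 Å MS, ClCH2CH2Cl, 70 °C, 11 added in portions over 3 h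
Reagents that add atoms: none
Why: Rhodium-carbenoid O–H insertion: Rh2(OAc)4 takes N2 from 11 to give a divalent-rhodium quinoid carbene whose carbene carbon (the future C8 of ring B) is strongly electrophilic, the phenolic oxygen of 5 adds to it, and the resulting aryloxonium phenolate is already aromatic, so proton transfer from the oxonium to the neighbouring phenolate oxygen and release of the catalyst should give 12 directly. The closest known reaction type is the O–H insertion of rhodium carbenes from diazo carbonyl compounds into alcohols and phenols, quinone diazides being established precursors of such quinoid carbenes. No ring is closed and no stereocentre is formed. The step reverses the polarity of ring B, so two oxygenated, nucleophilic arenes are joined without a metal centre having to carry both crowded aryl groups; bond formation at a planar carbene carbon has an early transition state and should tolerate two ortho substituents on each side. Regiochemistry is fixed by the position of the diazo group, which goes back to the nitro group of 6, and the product is symmetric, which prepares step 6. The selectivity needed is insertion into the hydroxyl of 5 in preference to ring contraction (Wolff rearrangement), to attack on the hydroxyl of a second molecule of 11 or on water, and to attack at C5 or C6 of ring A; the metal-bound carbene, the excess of 5, the slow addition of 11, the molecular sieves and the lactone-deactivated ring A are expected to secure it.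

Step 6
Reactants: 12 8-[4-(benzyloxy)-2,6-dihydroxyphenoxy]-7-methoxy-2H-chromen-2-one; 13 ethyl propiolate
Product: 15 5-(benzyloxy)-7-hydroxy-8-[(7-methoxy-2-oxo-2H-chromen-8-yl)oxy]-2H-chromen-2-one, via ethyl (Z)-3-{6-(benzyloxy)-2,4-dihydroxy-3-[(7-methoxy-2-oxo-2H-chromen-8-yl)oxy]phenyl}prop-2-enoate 14 (not isolated)
Conditions: HC≡CCO2Et (1.1 equiv), Pd(OAc)2 (5 mol%), NaOAc (0.2 equiv), HCO2H, rt
Reagents that add atoms: ethyl propiolate (13), C#CC(=O)OCC
Why: Palladium-catalysed hydroarylation of the alkynoate by the electron-rich phenol (a Pechmann-type annulation with a propiolate) should give the Z-cinnamate 14, which lactonizes onto the only free ortho hydroxyl; the two reactive CH positions of 12 are equivalent and O5 is benzylated, so only the 8-aryloxy-5-benzyloxy-7-hydroxy isomer can form, and the new lactone deactivates the ring against a second annulation.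

Step 7
Reactants: 15 5-(benzyloxy)-7-hydroxy-8-[(7-methoxy-2-oxo-2H-chromen-8-yl)oxy]-2H-chromen-2-one
Product: 16 5,7-dihydroxy-8-[(7-methoxy-2-oxo-2H-chromen-8-yl)oxy]-2H-chromen-2-one
Conditions: BCl3 (4 equiv), C6HMe5 (3 equiv), CH2Cl2, −78 °C to −30 °C; then H2O
Reagents that add atoms: none
Why: Lewis-acid debenzylation with a non-basic cation scavenger: BCl3 cleaves the aryl benzyl ether at low temperature while the unchelated aryl methyl ether, the diaryl ether and both lactones should remain, and pentamethylbenzene traps the benzyl cation before it can alkylate the phloroglucinol ring.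

## Compound list

1 | 2,3-dihydroxy-4-methoxybenzaldehyde | COc1ccc(C=O)c(O)c1O | starting material
2 | ethyl (triphenylphosphoranylidene)acetate | CCOC(=O)C=P(c1ccccc1)(c1ccccc1)c1ccccc1 | starting material
3 | ethyl (E)-3-(2,3-dihydroxy-4-methoxyphenyl)prop-2-enoate | CCOC(=O)/C=C/c1ccc(OC)c(O)c1O | intermediate
4 | ethyl (Z)-3-(2,3-dihydroxy-4-methoxyphenyl)prop-2-enoate | CCOC(=O)/C=C\c1ccc(OC)c(O)c1O | intermediate
5 | 8-hydroxy-7-methoxy-2H-chromen-2-one | COc1ccc2ccc(=O)oc2c1O | intermediate
6 | 2-nitrobenzene-1,3,5-triol | Oc1cc(O)c([N+](=O)[O-])c(O)c1 | starting material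
7 | benzyl bromide | BrCc1ccccc1 | starting material
8 | 5-(benzyloxy)-2-nitrobenzene-1,3-diol | O=[N+]([O-])c1c(O)cc(OCc2ccccc2)cc1O | intermediate
9 | 2-amino-5-(benzyloxy)benzene-1,3-diol | Nc1c(O)cc(OCc2ccccc2)cc1O | intermediate
10 | tert-butyl nitrite | CC(C)(C)ON=O | starting material
11 | 3-(benzyloxy)-6-diazo-5-hydroxycyclohexa-2,4-dien-1-one | O=C1C=C(OCc2ccccc2)C=C(O)C1=[N+]=[N-] | intermediate
12 | 8-[4-(benzyloxy)-2,6-dihydroxyphenoxy]-7-methoxy-2H-chromen-2-one | COc1ccc2ccc(=O)oc2c1Oc1c(O)cc(OCc2ccccc2)cc1O | intermediate
13 | ethyl propiolate | C#CC(=O)OCC | starting material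
14 | ethyl (Z)-3-{6-(benzyloxy)-2,4-dihydroxy-3-[(7-methoxy-2-oxo-2H-chromen-8-yl)oxy]phenyl}prop-2-enoate | CCOC(=O)/C=C\c1c(OCc2ccccc2)cc(O)c(Oc2c(OC)ccc3ccc(=O)oc23)c1O | intermediate
15 | 5-(benzyloxy)-7-hydroxy-8-[(7-methoxy-2-oxo-2H-chromen-8-yl)oxy]-2H-chromen-2-one | COc1ccc2ccc(=O)oc2c1Oc1c(O)cc(OCc2ccccc2)c2ccc(=O)oc12 | intermediate
16 | 5,7-dihydroxy-8-[(7-methoxy-2-oxo-2H-chromen-8-yl)oxy]-2H-chromen-2-one | COc1ccc2ccc(=O)oc2c1Oc1c(O)cc(O)c2ccc(=O)oc12 | target

## Step count and risks

Total: 7 steps. Longest linear sequence: 6 steps (steps 2 to 7, from 6); step 1 is a one-step side branch that joins at step 5.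

**Step 5 (key step).** The carbene may be diverted before it meets the phenol. Possible paths are ring contraction by Wolff rearrangement, insertion into the hydroxyl of a second molecule of 11 or into traces of water, and electrophilic attack on carbon of ring A instead of oxygen. The cause is that the hydroxyl of 5 is crowded and hydrogen-bonded to the neighbouring methoxy group, which makes it a modest nucleophile.
Fallback, from 11 together with 5, back at 12: KI in dilute H2SO4 should replace the diazo group by iodine (iododediazoniation) to give 5-(benzyloxy)-2-iodobenzene-1,3-diol F1. MOMCl and i-Pr2NEt would give 5-(benzyloxy)-2-iodo-1,3-bis(methoxymethoxy)benzene F2. An Ullmann ether synthesis of F2 with 5 (CuI, picolinic acid, K3PO4, DMSO, 90 °C) would give 8-[4-(benzyloxy)-2,6-bis(methoxymethoxy)phenoxy]-7-methoxy-2H-chromen-2-one F3. HCl in MeOH would remove both acetals and return 12.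

**Step 4.** Azo coupling of the newly formed diazonium ion with unreacted, very electron-rich 9, C-nitrosation of the ring, and loss of nitrogen on isolation may all erode the quinone diazide.
Fallback, from 8, back at 12, giving up the carbene for a copper coupling: MOMCl and i-Pr2NEt would cap both hydroxyls to give 5-(benzyloxy)-1,3-bis(methoxymethoxy)-2-nitrobenzene F4. Hydrogenation over sulfided Pt/C would give 4-(benzyloxy)-2,6-bis(methoxymethoxy)aniline F5. A non-aqueous Sandmeyer-type iodination (t-BuONO, I2, MeCN), in which the capped ring no longer couples, would give the iodide F2. The Ullmann coupling with 5 to the ether F3 and the acetal cleavage to 12 would follow as above.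

**Step 6.** A second hydroarylation at the remaining ring carbon of ring B, O-vinylation of a phenol instead of C–C bond formation, or acid-induced loss or migration of the benzyl group (which would free O5 and reopen the 6/8 choice) may occur.
Fallback, from 12, back at 15, in two regiosecure operations: Vilsmeier–Haack formylation (POCl3, DMF, MeCN, then H2O) should give, as the only possible C-formyl product of the symmetric ring, 6-(benzyloxy)-2,4-dihydroxy-3-[(7-methoxy-2-oxo-2H-chromen-8-yl)oxy]benzaldehyde F6. Wittig olefination with 2 in PhNEt2 at reflux would give ethyl (E)-3-{6-(benzyloxy)-2,4-dihydroxy-3-[(7-methoxy-2-oxo-2H-chromen-8-yl)oxy]phenyl}prop-2-enoate F7, which equilibrates with 14 and lactonizes to 15.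

**Step 2.** Over-alkylation, alkylation of a hydroxyl ortho to the nitro group, or C-benzylation may lower the selectivity for the para oxygen.
Fallback, from 6, back at 8: exhaustive benzylation (excess BnBr, K2CO3, DMF, 60 °C) would give 1,3,5-tris(benzyloxy)-2-nitrobenzene F8. BCl3 (2.2 equiv, CH2Cl2, −78 °C) would then be directed by chelation to a nitro oxygen and should remove only the two benzyl groups ortho to the nitro group, returning 8.

## Further compounds

F1 | step 5 | 5-(benzyloxy)-2-iodobenzene-1,3-diol | Oc1cc(OCc2ccccc2)cc(O)c1I
F2 | step 5 | 5-(benzyloxy)-2-iodo-1,3-bis(methoxymethoxy)benzene | COCOc1cc(OCc2ccccc2)cc(OCOC)c1I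
F3 | step 5 | 8-[4-(benzyloxy)-2,6-bis(methoxymethoxy)phenoxy]-7-methoxy-2H-chromen-2-one | COCOc1cc(OCc2ccccc2)cc(OCOC)c1Oc1c(OC)ccc2ccc(=O)oc12
F4 | step 4 | 5-(benzyloxy)-1,3-bis(methoxymethoxy)-2-nitrobenzene | COCOc1cc(OCc2ccccc2)cc(OCOC)c1[N+](=O)[O-]
F5 | step 4 | 4-(benzyloxy)-2,6-bis(methoxymethoxy)aniline | COCOc1cc(OCc2ccccc2)cc(OCOC)c1N
F6 | step 6 | 6-(benzyloxy)-2,4-dihydroxy-3-[(7-methoxy-2-oxo-2H-chromen-8-yl)oxy]benzaldehyde | O=Cc1c(OCc2ccccc2)cc(O)c(Oc2c(OC)ccc3ccc(=O)oc23)c1O
F7 | step 6 | ethyl (E)-3-{6-(benzyloxy)-2,4-dihydroxy-3-[(7-methoxy-2-oxo-2H-chromen-8-yl)oxy]phenyl}prop-2-enoate | CCOC(=O)/C=C/c1c(OCc2ccccc2)cc(O)c(Oc2c(OC)ccc3ccc(=O)oc23)c1O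
F8 | step 2 | 1,3,5-tris(benzyloxy)-2-nitrobenzene | O=[N+]([O-])c1c(OCc2ccccc2)cc(OCc2ccccc2)cc1OCc1ccccc1
A1 | alternative 1 | 5,7-bis(benzyloxy)-8-bromo-2H-chromen-2-one | O=c1ccc2c(OCc3ccccc3)cc(OCc3ccccc3)c(Br)c2o1
A2 | alternative 1 | 5,7-bis(benzyloxy)-8-[(7-methoxy-2-oxo-2H-chromen-8-yl)oxy]-2H-chromen-2-one | COc1ccc2ccc(=O)oc2c1Oc1c(OCc2ccccc2)cc(OCc2ccccc2)c2ccc(=O)oc12
A3 | alternative 2 | 2-diazocyclohexane-1,3-dione | O=C1CCCC(=O)C1=[N+]=[N-]
A4 | alternative 2 | 5,7-bis(benzyloxy)-8-hydroxy-2H-chromen-2-one | O=c1ccc2c(OCc3ccccc3)cc(OCc3ccccc3)c(O)c2o1
A5 | alternative 2 | 5,7-bis(benzyloxy)-8-[(2,6-dioxocyclohexyl)oxy]-2H-chromen-2-one | O=C1CCCC(=O)C1Oc1c(OCc2ccccc2)cc(OCc2ccccc2)c2ccc(=O)oc12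
A6 | alternative 2 | 5,7-bis(benzyloxy)-8-(2-hydroxy-6-methoxyphenoxy)-2H-chromen-2-one | COc1cccc(O)c1Oc1c(OCc2ccccc2)cc(OCc2ccccc2)c2ccc(=O)oc12
A7 | alternative 3 | diethyl 2-[(7-methoxy-2-oxo-2H-chromen-8-yl)oxy]propanedioate | CCOC(=O)C(Oc1c(OC)ccc2ccc(=O)oc12)C(=O)OCC
A8 | alternative 3 | dimethyl 2,4,6-trihydroxy-5-[(7-methoxy-2-oxo-2H-chromen-8-yl)oxy]benzene-1,3-dicarboxylate | COC(=O)c1c(O)c(C(=O)OC)c(O)c(Oc2c(OC)ccc3ccc(=O)oc23)c1O
A9 | alternative 3 | 7-methoxy-8-(2,4,6-trihydroxyphenoxy)-2H-chromen-2-one | COc1ccc2ccc(=O)oc2c1Oc1c(O)cc(O)cc1O
A10 | alternative 3 | 5,7-dihydroxy-6-[(7-methoxy-2-oxo-2H-chromen-8-yl)oxy]-2H-chromen-2-one | COc1ccc2ccc(=O)oc2c1Oc1c(O)cc2oc(=O)ccc2c1O
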